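## The problem

The target is a cembranolide: a 14-membered carbocycle (C1–C14) with E-trisubstituted alkenes at C3=C4 and C7=C8, a trisubstituted epoxide at C11–C12 and an acetate at C13. It is fused across C1–C2 to a trans α-methylene-γ-butyrolactone (C15, C16, C17). The ring problem is thus a macrocycle with one small ring on its rim, and any closure of the large ring must be made before, or in the presence of, that lactone.

The five stereocentres fall into two groups, C1/C2 at the ring fusion and C11/C12/C13 across the ring. C2 can control C1 if the C1–C15 bond is delivered from the C2 oxygen, and a free 13-hydroxyl can deliver the epoxide oxygen to C11=C12. The two groups are too far apart to control each other, so C2 and C13 each need an external source of chirality. Hydroxyl-directed epoxidation next to the C12 methyl gives the erythro epoxy alcohol, whereas the target is threo, so C13 must be inverted after it has done its directing work.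

The α-methylene lactone (bases, phosphines, hydrides), the epoxide next to an ester (acid), the allylic C2–O bond and the skipped 1,5-diene array (acid-induced transannular cyclisation) will not survive rough treatment.

The enabling feature is that, with C13 at the ketone level, C13 and the lactone carbonyl C16 are 1,5-related through C14–C1–C15, with ring-fusion carbon C1 at the centre. This is the retron of a [2+2] photocycloaddition/retro-aldol (de Mayo) sequence. Undoing it merges carbocycle and lactone into one 15-membered β-keto lactone with a vinyl group on C2, which is a farnesyl chain plus two two-carbon units.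

## Retrosynthesis

**23 ⇒ 22.** The C13–O(acetyl) bond is cut with inversion (Mitsunobu with acetic acid). The alternative, acetylating a 13S alcohol, would need a threo-selective epoxidation, which an allylic alcohol with only A(1,2) strain does not offer. Epoxy alcohol 22 has the erythro arrangement that directed epoxidation provides. The forward step must achieve SN2 at a carbinol flanked by a fully substituted epoxide carbon and must spare the methylene lactone.

**22 ⇒ 21.** Both epoxide C–O bonds are cut. A vanadium-bound 13-hydroxyl picks C11=C12 out of three trisubstituted alkenes and an enoate and sets C11 and C12 from C13. The precursor 21 has two stereocentres fewer.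

**21 ⇒ 20 ⇒ 16 ⇒ 15 ⇒ 14.** The C15=C17 bond is cut (Eschenmoser methylenation of the lactone enolate). It is placed after the C13 ketone has been reduced (15) and silylated (16), because a C13 ketone would enolise first and the enoate would not survive a hydride reduction. Ketone 14 is simpler by one stereocentre and has no Michael acceptor. The forward reduction must be reagent-controlled (13R).

**14 ⇒ 12 (through 13).** C1–C15 and C13–C14 are cut and C13–C15 is reconnected. Cutting any single ring bond of 14 leaves a lactone-bearing open chain with C1 and C2 to be set acyclically. This double cut removes the lactone ring, the carbocycle and the C1 stereocentre at once. It leaves macrolactone 12, whose only stereocentre is C2 and whose three E-alkenes are those of farnesol. The forward reaction must form C15–C1 across the ester tether, prefer the vinyl group to C3=C4, and put C14 trans to C3.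

**12 ⇒ 11 ⇒ 10.** The C13–C15 bond is cut (intramolecular Reformatsky reaction of bromoacetate-enal 10, then oxidation). The neighbouring cut at the C16–O ester bond (acylketene macrolactonisation) would need the C2 hydroxyl protected through three oxidation-level changes and then freed. The Reformatsky closure needs no protecting group.

**10 ⇒ 8 ⇒ 6 + 7.** The C13 oxygen is removed (allylic oxidation of the terminal E-methyl) and the ester bond to bromoacetyl bromide 7 is cut. This leaves the resolved bis-allylic alcohol 6.

**6 ⇒ 5 ⇒ 4 ⇒ 2 + 3 ⇒ 1.** The C1–C2 bond is cut (vinylmagnesium bromide 3 onto farnesal 2, from farnesol 1). C2 is resolved with a lipase through acetate 5.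

## Roads not taken

**Alternative 1:** The cut is C7=C8. Low-valent titanium from TiCl3(DME)1.5 and zinc–copper couple would couple the C7 aldehyde and the C8 methyl ketone of open-chain A2 to the 14-membered triene A1.
- Merits: carbonyl coupling is among the most dependable closures of 14-membered terpenoid rings and makes ring and alkene together. A1 already carries C17, so no methylenation is needed later.
- Weak points: an aldehyde/methyl ketone pair gives a trisubstituted alkene whose geometry the reagent does not control. Low-valent titanium tolerates neither lactone nor enoate, so C2, C13 and C16 travel as silyl ethers and the lactone needs several more steps, including differentiation of one primary from two secondary silyl ethers. C1, C2 and C13 must all be set in the acyclic chain.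
- Comparison: this ring closure is safer than step 9. Against that, the chosen plan takes all three E-alkenes intact from farnesol, sets C1 in the ring-forming step and is shorter.

**Alternative 2:** The cut is C11–C12, as an alkyne. Mo(≡CC6H4OMe-4)(OSiPh3)3 would metathesise the two methyl-capped alkynes of diyne A4 to cycloalkyne A3 with loss of 2-butyne.
- Merits: ring-closing alkyne metathesis is reliable for this ring size and tolerates the lactone. There is no geometry issue at closure, and C13 is propargylic in A4, so it can be set by asymmetric alkynylation. In C13 control this road is at least as good as the macrocyclic ketone reduction of step 10.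
- Weak points: the alkyne must still become the E-alkene with a methyl on C12 (hydroxyl-directed trans-hydrostannation with [Cp*RuCl]4/Bu3SnH, then methylation), two further steps with a regiochemical demand. A4 needs three stereocentres and two butynyl arms assembled from several building blocks.
- Comparison: the closure is more certain than step 9. The chosen plan sets against it a C3–C13 chain that comes ready-made with its methyl-bearing E-alkenes, and one stereocentre (C1) that need not be built in the open chain.

**Alternative 3:** The cut is C6–C7. 9-BBN would hydroborate the terminal alkene of the C3=C4–C5=C6 diene of A6 at C6, and Pd(dppf)Cl2 with AsPh3 and Cs2CO3 would couple the alkylborane with the E-alkenyl iodide at C7 to give A5.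
- Merits: the coupling is mild, lactone-tolerant and stereoretentive. A5 is the same compound as 16, so the last four steps of the present route would be shared. This is the most direct competitor and the more certain way to 16.
- Weak points: hydroboration of a conjugated diene terminus is less clean than that of an isolated vinyl group. A6 needs the trans-lactone (C1, C2), the 13R silyl ether and the E-iodide, each made separately, so reaching A6 should cost clearly more steps than the eleven that lead to 16 here.
- Comparison: reliability lies with this alternative. The chosen plan sets against it brevity, a single early stereocentre and a terpenoid chain taken whole from farnesol.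

Key step: step 9

Remark: cembrane numbering is used for all macrocycles (ring C1–C14; C15 lactone α-carbon on C1; C16 lactone carbonyl bound through oxygen to C2; C17 exocyclic methylene; methyls on C4, C8, C12). The target is (1R,2S,11R,12S,13S). The descriptor of C2 changes from R to S at step 12, and that of C12 from R to S at step 15, only through changed priorities.

## Route

Step 1
Reactants: 1 (2E,6E)-farnesol
Product: 2 (2E,6E)-farnesal
Conditions: MnO2 (activated, 15 equiv), CH2Cl2, rt
Reagents that add atoms: none
Why: Allylic oxidation on MnO2 stops at the enal, leaves the isolated trisubstituted alkenes alone and keeps the 2E geometry under neutral conditions.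

Step 2
Reactants: 2 (2E,6E)-farnesal; 3 vinylmagnesium bromide
Product: 4 rac-(4E,8E)-5,9,13-trimethyltetradeca-1,4,8,12-tetraen-3-ol
Conditions: THF, −78 → 0 °C; aq NH4Cl
Reagents that add atoms: none
Why: Grignard 1,2-addition to a β,β-disubstituted enal forms the C1–C2 bond and the bis-allylic carbinol (racemic at C2).

Step 3
Reactants: 4 rac-(4E,8E)-5,9,13-trimethyltetradeca-1,4,8,12-tetraen-3-ol
Product: 5 (3R,4E,8E)-5,9,13-trimethyltetradeca-1,4,8,12-tetraen-3-yl acetate
Conditions: Candida antarctica lipase B (immobilised), vinyl acetate (3 equiv), hexane, 30 °C, run to about half conversion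
Reagents that add atoms: vinyl acetate CC(=O)OC=C
Why: Lipase kinetic resolution by transesterification; by Kazlauskas' rule the enantiomer with the vinyl group in the medium pocket and the trisubstituted alkenyl chain as the large group is acylated, which is 3R (C2 of the target skeleton). The unreacted S enantiomer of 4 is separated by chromatography.

Step 4
Reactants: 5 (3R,4E,8E)-5,9,13-trimethyltetradeca-1,4,8,12-tetraen-3-yl acetate
Product: 6 (3R,4E,8E)-5,9,13-trimethyltetradeca-1,4,8,12-tetraen-3-ol
Conditions: K2CO3 (0.2 equiv), MeOH, 0 °C → rt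
Reagents that add atoms: none
Why: Base-catalysed methanolysis of the acetate; the C–O bond at the stereocentre is not broken, so the configuration is kept.

Step 5
Reactants: 6 (3R,4E,8E)-5,9,13-trimethyltetradeca-1,4,8,12-tetraen-3-ol; 7 bromoacetyl bromide
Product: 8 (3R,4E,8E)-5,9,13-trimethyltetradeca-1,4,8,12-tetraen-3-yl bromoacetate
Conditions: pyridine, CH2Cl2, −20 → 0 °C
Reagents that add atoms: none
Why: O-acylation with an acyl bromide; it brings in C15 and C16 together with the halide needed for ring closure, under non-acidic conditions that spare the bis-allylic C–O bond.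

Step 6
Reactants: 8 (3R,4E,8E)-5,9,13-trimethyltetradeca-1,4,8,12-tetraen-3-yl bromoacetate
Product: 10 (3R,4E,8E,12E)-5,9,13-trimethyl-14-oxotetradeca-1,4,8,12-tetraen-3-yl bromoacetate, via allylic alcohol 9 (not isolated)
Conditions: SeO2 (0.3 equiv), t-BuOOH (2 equiv), salicylic acid (0.1 equiv), CH2Cl2, 0 °C → rt; then MnO2, CH2Cl2, rt
Reagents that add atoms: selenium dioxide O=[Se]=O; tert-butyl hydroperoxide CC(C)(C)OO
Why: Sharpless catalytic SeO2 allylic oxidation (ene reaction, then [2,3]-shift) attacks the E-methyl of the terminal, most electron-rich and least hindered trisubstituted alkene, as with farnesyl acetate. The alkene next to the acyloxy-bearing carbon is deactivated, and MnO2 carries the remaining allylic alcohol 9 on to the E-enal.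

Step 7
Reactants: 10 (3R,4E,8E,12E)-5,9,13-trimethyl-14-oxotetradeca-1,4,8,12-tetraen-3-yl bromoacetate
Product: 11 (4RS,5E,9E,13E,15R)-15-ethenyl-4-hydroxy-5,9,13-trimethyl-1-oxacyclopentadeca-5,9,13-trien-2-one
Conditions: SmI2 (3 equiv), THF, slow addition of 10 (final 2 mM), 0 °C; aq NH4Cl
Reagents that add atoms: none
Why: Intramolecular samarium Reformatsky reaction: divalent samarium reduces the C–Br bond and the trivalent samarium enolate adds 1,2 to the enal, forming C13–C15 and the 15-membered lactone. Both C13 epimers are carried on because the next step removes that centre.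

Step 8
Reactants: 11 (4RS,5E,9E,13E,15R)-15-ethenyl-4-hydroxy-5,9,13-trimethyl-1-oxacyclopentadeca-5,9,13-trien-2-one
Product: 12 (5E,9E,13E,15R)-15-ethenyl-5,9,13-trimethyl-1-oxacyclopentadeca-5,9,13-triene-2,4-dione
Conditions: Dess–Martin periodinane, pyridine, CH2Cl2, 0 °C → rt
Reagents that add atoms: none
Why: Dess–Martin oxidation of an allylic β-hydroxy ester to the β-keto ester; pyridine buffers the acetic acid so that the doubly allylic C2–O bond does not ionise.

Step 9
Reactants: 12 (5E,9E,13E,15R)-15-ethenyl-5,9,13-trimethyl-1-oxacyclopentadeca-5,9,13-triene-2,4-dione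
Product: 14 (1R,2R,3E,7E,11E)-13-oxo-17-norcembra-3,7,11-trien-16,2-olide, via cyclobutanol photoadduct 13 (not isolated)
Conditions: [Ir(dF(CF3)ppy)2(dtbbpy)]PF6 (2 mol %), 450 nm LEDs, degassed ClCH2CH2Cl (1 mM), 50 °C; then DBU (0.2 equiv), t-BuOH (5 equiv), 0 °C
Reagents that add atoms: none
Why: Proposed new method: triplet energy transfer from the iridium sensitiser (triplet energy about 61 kcal/mol) should reach only the hydrogen-bonded enol of 12, whose C11=C12–C13(OH)=C15–C16=O dienoate chromophore lies below the plain enone of the keto tautomer and of 14, and the twisted enol triplet then adds across the C2 vinyl group in two stages as in a de Mayo reaction. The first bond C15–C1 closes the γ-lactone ring by 1,5-closure (5-exo-trig, rule of five) across the three-atom C16–O–C2 tether, the second bond C13–C14 closes the cis-fused cyclobutanol 13 by 4-exo recombination of the 1,4-biradical, and DBU then cleaves C13–C15 of this strained β-hydroxy ester by retro-aldol reaction, so that the 14-membered carbocycle arises by two-carbon ring expansion (C14 and C1 inserted between C13 and C15) and not by a closure of its own. The closest known reactions are the de Mayo reaction of enolised 1,3-diketones, the intramolecular dioxinone photocycloaddition–fragmentation and the visible-light sensitised [2+2] cycloaddition of 1,3-dienes with unactivated alkenes; an enolised β-keto ester reacting across the ester tether of a macrolactone has no precedent. C1 is the only new stereocentre that survives (C13 and C15 of 13 are erased by the fragmentation) and it is set by C2 in the first bond: in the chair-like five-ring transition state the C2–C3 bond is pseudo-equatorial and C2–H eclipses the vinyl group, so C14 ends trans to C3 and the lactone is trans-fused (1R from 2R). Regiochemistry is fixed by the tether, since C15 can reach only C1 in a five-membered array. Chemoselectivity over C3=C4, which hangs on the same tether, is expected because its biradical would have to close C13–C4 between two fully substituted carbons across the ring and should revert, and over the C7=C8/C11=C12 1,5-diene because a crossed addition would have to join the methyl-bearing carbons C12 and C8. E/Z isomerisation at C11=C12 in the triplet is reversible and funnels back, whereas the fragmentation is irreversible. The five-ring closure needs the minor s-cis rotamer of the ester, so the quantum yield will be low; the warm, moderately polar solvent raises the share of this rotamer, and the product, which the sensitiser cannot excite, tolerates long irradiation.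

Step 10
Reactants: 14 (1R,2R,3E,7E,11E)-13-oxo-17-norcembra-3,7,11-trien-16,2-olide
Product: 15 (1R,2R,3E,7E,11E,13R)-13-hydroxy-17-norcembra-3,7,11-trien-16,2-olide
Conditions: (S)-2-methyl-CBS-oxazaborolidine (0.3 equiv), catecholborane (1.5 equiv), toluene, −78 °C
Reagents that add atoms: none
Why: Corey–Bakshi–Shibata reduction; the α-methyl alkenyl group (C12) acts as the large substituent and C14H2 as the small one, so the S catalyst delivers hydride to the face that gives 13R. Catecholborane at −78 °C touches neither the lactone nor the trisubstituted alkenes.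

Step 11
Reactants: 15 (1R,2R,3E,7E,11E,13R)-13-hydroxy-17-norcembra-3,7,11-trien-16,2-olide
Product: 16 (1R,2R,3E,7E,11E,13R)-13-(tert-butyldimethylsilyloxy)-17-norcembra-3,7,11-trien-16,2-olide
Conditions: TBSCl, imidazole, DMF, rt
Reagents that add atoms: tert-butyldimethylsilyl chloride CC(C)(C)[Si](C)(C)Cl
Why: Silylation of a secondary allylic alcohol; it masks the hydroxyl for the enolate chemistry and prevents translactonisation to C13.

Step 12
Reactants: 16 (1R,2R,3E,7E,11E,13R)-13-(tert-butyldimethylsilyloxy)-17-norcembra-3,7,11-trien-16,2-olide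
Product: 20 (1R,2S,3E,7E,11E,13R)-13-(tert-butyldimethylsilyloxy)cembra-3,7,11,15(17)-tetraen-16,2-olide, via lithium enolate 17 (not isolated), via Mannich base 18 (not isolated), via methiodide 19 (not isolated)
Conditions: LDA, THF, −78 °C; CH2=NMe2+ I−, −78 → 0 °C; then MeI, CH2Cl2, rt; then DBU, rt
Reagents that add atoms: Eschenmoser's salt (dimethylmethyleneammonium iodide) C=[N+](C)C.[I-]
Why: Eschenmoser α-methylenation: the lactone enolate is aminomethylated at C15, the amine is quaternised and trimethylamine is eliminated to give the exocyclic C15=C17 bond. No other carbonyl or acidic site is left in 16, and C1 is not enolisable.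

Step 13
Reactants: 20 (1R,2S,3E,7E,11E,13R)-13-(tert-butyldimethylsilyloxy)cembra-3,7,11,15(17)-tetraen-16,2-olide
Product: 21 (1R,2S,3E,7E,11E,13R)-13-hydroxycembra-3,7,11,15(17)-tetraen-16,2-olide
Conditions: HF·pyridine, pyridine, THF, 0 °C → rt
Reagents that add atoms: none
Why: Buffered fluoride desilylation; these non-basic, weakly nucleophilic conditions leave the methylene lactone and the allylic C2–O bond alone.

Step 14
Reactants: 21 (1R,2S,3E,7E,11E,13R)-13-hydroxycembra-3,7,11,15(17)-tetraen-16,2-olide
Product: 22 (1R,2S,3E,7E,11R,12R,13R)-11,12-epoxy-13-hydroxycembra-3,7,15(17)-trien-16,2-olide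
Conditions: VO(acac)2 (5 mol %), t-BuOOH (1.5 equiv), CH2Cl2, 0 °C
Reagents that add atoms: tert-butyl hydroperoxide CC(C)(C)OO
Why: Vanadium-catalysed hydroxyl-directed epoxidation reaches only the allylic C11=C12 bond. A(1,2) strain between the C12 methyl and the carbinol substituent places C13–H near the alkene plane, so oxygen is delivered to the face that gives the erythro epoxy alcohol, which sets 11R and the C12 configuration of the target from 13R.

Step 15
Reactants: 22 (1R,2S,3E,7E,11R,12R,13R)-11,12-epoxy-13-hydroxycembra-3,7,15(17)-trien-16,2-olide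
Product: 23 (1R,2S,3E,7E,11R,12S,13S)-13-acetoxy-11,12-epoxycembra-3,7,15(17)-trien-16,2-olide
Conditions: PPh3, DIAD (premixed), AcOH, toluene, 0 °C → rt
Reagents that add atoms: acetic acid CC(O)=O
Why: Mitsunobu esterification with inversion at C13 turns the erythro epoxy alcohol into the threo acetate in one step. Premixing phosphine and azodicarboxylate keeps free PPh3 away from the methylene lactone.

## Compound list

1 | (2E,6E)-farnesol | CC(C)=CCC/C(C)=C/CC/C(C)=C/CO | starting material
2 | (2E,6E)-farnesal | CC(C)=CCC/C(C)=C/CC/C(C)=C/C=O | intermediate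
3 | vinylmagnesium bromide | C=C[Mg]Br | starting material
4 | rac-(4E,8E)-5,9,13-trimethyltetradeca-1,4,8,12-tetraen-3-ol | C=CC(O)/C=C(\C)CC/C=C(\C)CCC=C(C)C | intermediate
5 | (3R,4E,8E)-5,9,13-trimethyltetradeca-1,4,8,12-tetraen-3-yl acetate | C=C[C@@H](OC(C)=O)/C=C(\C)CC/C=C(\C)CCC=C(C)C | intermediate
6 | (3R,4E,8E)-5,9,13-trimethyltetradeca-1,4,8,12-tetraen-3-ol | C=C[C@@H](O)/C=C(\C)CC/C=C(\C)CCC=C(C)C | intermediate
7 | bromoacetyl bromide | O=C(Br)CBr | starting material
8 | (3R,4E,8E)-5,9,13-trimethyltetradeca-1,4,8,12-tetraen-3-yl bromoacetate | C=C[C@@H](OC(=O)CBr)/C=C(\C)CC/C=C(\C)CCC=C(C)C | intermediate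
9 | (3R,4E,8E,12E)-14-hydroxy-5,9,13-trimethyltetradeca-1,4,8,12-tetraen-3-yl bromoacetate | C=C[C@@H](OC(=O)CBr)/C=C(\C)CC/C=C(\C)CC/C=C(\C)CO | intermediate
10 | (3R,4E,8E,12E)-5,9,13-trimethyl-14-oxotetradeca-1,4,8,12-tetraen-3-yl bromoacetate | C=C[C@@H](OC(=O)CBr)/C=C(\C)CC/C=C(\C)CC/C=C(\C)C=O | intermediate
11 | (4RS,5E,9E,13E,15R)-15-ethenyl-4-hydroxy-5,9,13-trimethyl-1-oxacyclopentadeca-5,9,13-trien-2-one | C=C[C@H]1OC(=O)CC(O)/C(C)=C/CC/C(C)=C/CC/C(C)=C/1 | intermediate
12 | (5E,9E,13E,15R)-15-ethenyl-5,9,13-trimethyl-1-oxacyclopentadeca-5,9,13-triene-2,4-dione (15-membered β-keto lactone; C2 vinyl) | C=C[C@H]1OC(=O)CC(=O)/C(C)=C/CC/C(C)=C/CC/C(C)=C/1 | intermediate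
13 | cyclobutanol photoadduct of 12 (cis-fused 2-oxabicyclo[3.2.0]heptan-3-one from new bonds C1–C15 and C13–C14; 13-hydroxy, C13 epimers; C2 and C13 bridged by the C3–C12 chain) | O=C1O[C@H]2/C=C(\C)CC/C=C(\C)CC/C=C(\C)C3(O)C[C@@H]2[C@@H]13 | intermediate
14 | (1R,2R,3E,7E,11E)-13-oxo-17-norcembra-3,7,11-trien-16,2-olide (trans-fused γ-lactone on the 14-membered enone) | C1C(=O)O[C@H]2/C=C(\C)CC/C=C(\C)CC/C=C(\C)C(=O)C[C@H]12 | intermediate
15 | (1R,2R,3E,7E,11E,13R)-13-hydroxy-17-norcembra-3,7,11-trien-16,2-olide | C1C(=O)O[C@H]2/C=C(\C)CC/C=C(\C)CC/C=C(\C)[C@H](O)C[C@H]12 | intermediate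
16 | (1R,2R,3E,7E,11E,13R)-13-(tert-butyldimethylsilyloxy)-17-norcembra-3,7,11-trien-16,2-olide | C1C(=O)O[C@H]2/C=C(\C)CC/C=C(\C)CC/C=C(\C)[C@H](O[Si](C)(C)C(C)(C)C)C[C@H]12 | intermediate
17 | lithium enolate of 16 (C15=C16–OLi) | C1=C(O[Li])O[C@H]2/C=C(\C)CC/C=C(\C)CC/C=C(\C)[C@H](O[Si](C)(C)C(C)(C)C)C[C@H]12 | intermediate
18 | 15-(dimethylaminomethyl) derivative of 16 (Mannich base; C15 epimers) | CN(C)CC1C(=O)O[C@H]2/C=C(\C)CC/C=C(\C)CC/C=C(\C)[C@H](O[Si](C)(C)C(C)(C)C)C[C@H]12 | intermediate
19 | 15-(trimethylammoniomethyl) derivative of 16, iodide | C[N+](C)(C)CC1C(=O)O[C@H]2/C=C(\C)CC/C=C(\C)CC/C=C(\C)[C@H](O[Si](C)(C)C(C)(C)C)C[C@H]12.[I-] | intermediate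
20 | (1R,2S,3E,7E,11E,13R)-13-(tert-butyldimethylsilyloxy)cembra-3,7,11,15(17)-tetraen-16,2-olide | C=C1C(=O)O[C@H]2/C=C(\C)CC/C=C(\C)CC/C=C(\C)[C@H](O[Si](C)(C)C(C)(C)C)C[C@H]12 | intermediate
21 | (1R,2S,3E,7E,11E,13R)-13-hydroxycembra-3,7,11,15(17)-tetraen-16,2-olide | C=C1C(=O)O[C@H]2/C=C(\C)CC/C=C(\C)CC/C=C(\C)[C@H](O)C[C@H]12 | intermediate
22 | (1R,2S,3E,7E,11R,12R,13R)-11,12-epoxy-13-hydroxycembra-3,7,15(17)-trien-16,2-olide (erythro epoxy alcohol) | C=C1C(=O)O[C@H]2/C=C(\C)CC/C=C(\C)CC[C@H]3O[C@]3(C)[C@H](O)C[C@H]12 | intermediate
23 | (1R,2S,3E,7E,11R,12S,13S)-13-acetoxy-11,12-epoxycembra-3,7,15(17)-trien-16,2-olide | C=C1C(=O)O[C@H]2/C=C(\C)CC/C=C(\C)CC[C@H]3O[C@]3(C)[C@@H](OC(C)=O)C[C@H]12 | target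

## Step count and least certain steps

Total: 15 steps. Longest linear sequence: 15 steps (1 → 23).

**Step 9 (key step, proposed new method).**
- What may go wrong: the ester stays s-trans during the triplet lifetime, so the five-ring closure C15–C1 is not reached and only E/Z scrambling at C11=C12 is seen. Material may then leak slowly through attack on C3=C4 or through hydrogen transfer within the biradical. Closure with C14 cis to C3 would give the cis-fused lactone.
- Fallback (known chemistry, from 6, back at 14): the same ring-fusion bonds are made in the ground state. Acylation of 6 with acryloyl chloride would give the acrylate F1. Ring-closing metathesis with the second-generation Grubbs catalyst RuCl2(=CHPh)(SIMes)(PCy3) would close C15=C1 to the butenolide F2 with loss of ethene; the ruthenium carbene starts at the vinyl group and leaves trisubstituted C3=C4 alone, which settles the chemoselectivity the photoreaction leaves open. SeO2/t-BuOOH followed by MnO2 would give the enal F3, zinc Reformatsky addition of allyl bromoacetate the β-hydroxy ester F4, and Dess–Martin oxidation the β-keto ester F5. With Cs2CO3 in MeCN at high dilution the β-keto ester carbon (the future C14) should add to C1 of the butenolide anti to the C3 substituent (reversible intramolecular Michael addition) and close the 14-membered keto diester F6. Pd(PPh3)4 and morpholine would then remove the allyl ester with decarboxylation and give 14.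

**Step 7.**
- What may go wrong: intermolecular aldol or pinacol coupling of the enal, or simple reduction of the bromoacetate to the acetate, may outrun closure of the 15-membered ring.
- Fallback (from 6, back at 12): the ring is closed at the ester bond instead. Silylation of 6 (TBSCl, imidazole) would give the silyl ether F7. SeO2/t-BuOOH then MnO2 would give the enal F8, and NaClO2/NaH2PO4/2-methyl-2-butene the acid F9. Meldrum's acid with DCC and DMAP would give the acyl Meldrum's acid F10, and HF·pyridine would free the C2 hydroxyl in F11. In refluxing toluene at high dilution F11 should lose acetone and CO2 to an acylketene that the C2 hydroxyl traps, giving 12 directly.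

**Step 10.**
- What may go wrong: poor facial selectivity, because the two groups flanking the ketone are of similar size and the macrocycle may impose its own preference for peripheral attack.
- Fallback (from 14, back at 15): substrate-controlled Luche reduction (NaBH4, CeCl3·7H2O, MeOH, −78 °C) and separation. The 13R fraction is 15. The 13S alcohol F12 would be inverted by Mitsunobu reaction with 4-nitrobenzoic acid to the 13R ester F13 and methanolysed (K2CO3, MeOH) to 15.

**Step 15.**
- What may go wrong: sluggish SN2 displacement at C13 next to the fully substituted epoxide carbon, leading to elimination or to retention through epoxide participation. Conjugate addition of the phosphine to the methylene lactone is a further risk.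
- Fallback (from 22, back at 23): activation and displacement are separated and no phosphine is used. Chloromethanesulfonyl chloride and pyridine would give the chloromethanesulfonate F14, and CsOAc with 18-crown-6 in toluene at 80 °C would displace it with inversion to 23.

## Further compounds

F1 | step 9 | (3R,4E,8E)-5,9,13-trimethyltetradeca-1,4,8,12-tetraen-3-yl acrylate | C=C[C@@H](OC(=O)C=C)/C=C(\C)CC/C=C(\C)CCC=C(C)C
F2 | step 9 | (5R)-5-[(1E,5E)-2,6,10-trimethylundeca-1,5,9-trien-1-yl]furan-2(5H)-one | O=C1C=C[C@H](/C=C(\C)CC/C=C(\C)CCC=C(C)C)O1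
F3 | step 9 | (2E,6E,10E)-2,6,10-trimethyl-11-[(2R)-5-oxo-2,5-dihydrofuran-2-yl]undeca-2,6,10-trienal | O=C1C=C[C@H](/C=C(\C)CC/C=C(\C)CC/C=C(\C)C=O)O1
F4 | step 9 | allyl (4E,8E,12E)-3-hydroxy-4,8,12-trimethyl-13-[(2R)-5-oxo-2,5-dihydrofuran-2-yl]trideca-4,8,12-trienoate | O=C1C=C[C@H](/C=C(\C)CC/C=C(\C)CC/C=C(\C)C(O)CC(=O)OCC=C)O1
F5 | step 9 | allyl (4E,8E,12E)-4,8,12-trimethyl-3-oxo-13-[(2R)-5-oxo-2,5-dihydrofuran-2-yl]trideca-4,8,12-trienoate | O=C1C=C[C@H](/C=C(\C)CC/C=C(\C)CC/C=C(\C)C(=O)CC(=O)OCC=C)O1
F6 | step 9 | allyl (1S,2R,3E,7E,11E)-13-oxo-17-norcembra-3,7,11-trien-16,2-olide-14-carboxylate (C14 epimers) | C1C(=O)O[C@H]2/C=C(\C)CC/C=C(\C)CC/C=C(\C)C(=O)C(C(=O)OCC=C)[C@H]12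
F7 | step 7 | (3R,4E,8E)-3-(tert-butyldimethylsilyloxy)-5,9,13-trimethyltetradeca-1,4,8,12-tetraene | C=C[C@@H](O[Si](C)(C)C(C)(C)C)/C=C(\C)CC/C=C(\C)CCC=C(C)C
F8 | step 7 | (2E,6E,10E,12R)-12-(tert-butyldimethylsilyloxy)-2,6,10-trimethyltetradeca-2,6,10,13-tetraenal | C=C[C@@H](O[Si](C)(C)C(C)(C)C)/C=C(\C)CC/C=C(\C)CC/C=C(\C)C=O
F9 | step 7 | (2E,6E,10E,12R)-12-(tert-butyldimethylsilyloxy)-2,6,10-trimethyltetradeca-2,6,10,13-tetraenoic acid | C=C[C@@H](O[Si](C)(C)C(C)(C)C)/C=C(\C)CC/C=C(\C)CC/C=C(\C)C(=O)O
F10 | step 7 | 5-[(2E,6E,10E,12R)-12-(tert-butyldimethylsilyloxy)-1-hydroxy-2,6,10-trimethyltetradeca-2,6,10,13-tetraenylidene]-2,2-dimethyl-1,3-dioxane-4,6-dione | C=C[C@@H](O[Si](C)(C)C(C)(C)C)/C=C(\C)CC/C=C(\C)CC/C=C(\C)C(O)=C1C(=O)OC(C)(C)OC1=O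
F11 | step 7 | 5-[(2E,6E,10E,12R)-1,12-dihydroxy-2,6,10-trimethyltetradeca-2,6,10,13-tetraenylidene]-2,2-dimethyl-1,3-dioxane-4,6-dione | C=C[C@@H](O)/C=C(\C)CC/C=C(\C)CC/C=C(\C)C(O)=C1C(=O)OC(C)(C)OC1=O
F12 | step 10 | (1R,2R,3E,7E,11E,13S)-13-hydroxy-17-norcembra-3,7,11-trien-16,2-olide | C1C(=O)O[C@H]2/C=C(\C)CC/C=C(\C)CC/C=C(\C)[C@@H](O)C[C@H]12
F13 | step 10 | (1R,2R,3E,7E,11E,13R)-13-(4-nitrobenzoyloxy)-17-norcembra-3,7,11-trien-16,2-olide | C1C(=O)O[C@H]2/C=C(\C)CC/C=C(\C)CC/C=C(\C)[C@H](OC(=O)c3ccc(cc3)[N+](=O)[O-])C[C@H]12
F14 | step 15 | chloromethanesulfonate of 22 at the C13 oxygen (13R) | C=C1C(=O)O[C@H]2/C=C(\C)CC/C=C(\C)CC[C@H]3O[C@]3(C)[C@H](OS(=O)(=O)CCl)C[C@H]12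
A1 | alternative 1 | (1R,2S,3E,7E,11E,13R)-2,13,16-tris(tert-butyldimethylsilyloxy)cembra-3,7,11,15(17)-tetraene | C=C(CO[Si](C)(C)C(C)(C)C)[C@H]1C[C@@H](O[Si](C)(C)C(C)(C)C)/C(C)=C/CC/C(C)=C/CC/C(C)=C/[C@@H]1O[Si](C)(C)C(C)(C)C
A2 | alternative 1 | 7,8-seco keto aldehyde of A1 (C7 aldehyde; C8 methyl ketone) | CC(=O)CC/C=C(\C)[C@H](O[Si](C)(C)C(C)(C)C)C[C@H](C(=C)CO[Si](C)(C)C(C)(C)C)[C@@H](O[Si](C)(C)C(C)(C)C)/C=C(\C)CCC=O
A3 | alternative 2 | lactone-fused 14-membered 3,7-dien-11-yne with 13R triethylsilyl ether | C1C(=O)O[C@H]2/C=C(\C)CC/C=C(\C)CCC#C[C@H](O[Si](CC)(CC)CC)C[C@H]12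
A4 | alternative 2 | open-chain lactone diyne with methyl-capped alkynes at C11 and C12 | CC#CCC/C(C)=C/CC/C(C)=C/[C@@H]1OC(=O)C[C@H]1C[C@@H](O[Si](CC)(CC)CC)C#CC
A5 | alternative 3 | (1R,2R,3E,7E,11E,13R)-13-(tert-butyldimethylsilyloxy)-17-norcembra-3,7,11-trien-16,2-olide (identical with 16) | C1C(=O)O[C@H]2/C=C(\C)CC/C=C(\C)CC/C=C(\C)[C@H](O[Si](C)(C)C(C)(C)C)C[C@H]12
A6 | alternative 3 | open-chain lactone with the C3=C4–C5=C6 diene on C2 and the E-C7 alkenyl iodide | C=C/C(C)=C/[C@@H]1OC(=O)C[C@H]1C[C@@H](O[Si](C)(C)C(C)(C)C)/C(C)=C/CC/C(C)=C/I
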